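**Strategy.** The route rests on cutting the C2–C1′ bond of ring C. C2, the only stereocentre, carries the phenyl ring and lies β to the C4 carbonyl through C3, so it can be made by 1,4-addition of a phenyl group to a flat chromone. One rhodium–chiral diene-catalysed addition of phenylboronic acid forms this bond and sets (2S) without closing a ring. The precursor is 6-geranyl-5,7-bis(methoxymethoxy)chromone. Its 6-substitution is fixed by metalating 1-silyloxy-3,5-bis(methoxymethoxy)benzene at the carbon flanked by both acetal ethers. Ring C is then built on the desilylated phenol by formylation, ethynyl Grignard addition and oxidation. Acid methanolysis of the acetal ethers ends the synthesis.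

Key step: step 8

Remark (structure check): the target is read as (2S)-5,7-dihydroxy-6-[(2E)-3,7-dimethylocta-2,6-dien-1-yl]-2-phenyl-2,3-dihydro-4H-chromen-4-one. The geranyl group sits on C6 of ring A, between the C5 and C7 oxygens and para to the ring oxygen O1. C2 is S (O1 > phenyl > C3 > H). The structures of the chromone and of its arylation product agree with this reading and need no correction. "Geranyl" below always means the (2E)-3,7-dimethylocta-2,6-dien-1-yl group.

Remark (design): the third phloroglucinol oxygen is capped as a bulky, non-coordinating TIPS ether so that metalation can only occur between the two MOM ethers. After desilylation the phenol has two equivalent ortho positions, so the acyl carbon can only enter meta to geranyl. Ring C is closed under neutral to basic conditions through an ynone, which avoids an acid-promoted closure in the presence of the MOM ethers.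

Assumption: the (S,S) antipode of 2,5-diphenylbicyclo[2.2.2]octa-2,5-diene is assigned, by analogy with cyclic enones, as the ligand that delivers phenyl to the face giving (2S). The sense should be checked on the first run, and the mirror-image ligand taken if (2R) is found.

Step 1
Reactants: 1 phloroglucinol (benzene-1,3,5-triol)
Product: 2 5-[(triisopropylsilyl)oxy]benzene-1,3-diol
Conditions: TIPSCl (1.0 equiv), 1 (3 equiv), imidazole (1.5 equiv), DMF, 0 °C to rt; excess 1 removed by aqueous wash
Reagents that add atoms: chlorotriisopropylsilane (TIPSCl), CC(C)[Si](Cl)(C(C)C)C(C)C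
Why: O-silylation of a phenol, in which the three hydroxyls are equivalent, and the excess of triol together with the bulky silyl chloride should hold the reaction at the mono-ether.

Step 2
Reactants: 2 5-[(triisopropylsilyl)oxy]benzene-1,3-diol
Product: 3 [3,5-bis(methoxymethoxy)phenoxy]triisopropylsilane
Conditions: MOMCl (3 equiv), i-Pr2NEt (4 equiv), CH2Cl2, 0 °C to rt
Reagents that add atoms: chloromethyl methyl ether (MOMCl), COCCl
Why: O-alkylation of the two remaining phenols to acetal ethers under amine base, conditions that leave an aryl TIPS ether intact.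

Step 3
Reactants: 3 [3,5-bis(methoxymethoxy)phenoxy]triisopropylsilane; 4 geranyl bromide [(2E)-1-bromo-3,7-dimethylocta-2,6-diene]
Product: 6 [4-geranyl-3,5-bis(methoxymethoxy)phenoxy]triisopropylsilane, via aryllithium 5 (not isolated)
Conditions: n-BuLi (1.15 equiv), THF, 0 °C, 1 h; CuBr·SMe2 (10 mol %), then 4 (1.2 equiv), −78 to 0 °C
Reagents that add atoms: none
Why: Directed ortho-metalation at C4, the position chelated by both OMOM groups and left open by the shielding OTIPS group, followed by copper-assisted SN2 allylation at the primary carbon of 4 (γ-attack would build a quaternary centre beside a 2,6-disubstituted arene), so the (E)-alkene should be carried over unchanged.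

Step 4
Reactants: 6 [4-geranyl-3,5-bis(methoxymethoxy)phenoxy]triisopropylsilane
Product: 7 4-geranyl-3,5-bis(methoxymethoxy)phenol
Conditions: TBAF (1.2 equiv), AcOH (1.2 equiv), THF, 0 °C
Reagents that add atoms: none
Why: Fluoride-mediated desilylation of an aryl silyl ether, buffered with acetic acid so that no free phenoxide lingers, with MOM ethers and alkenes inert to fluoride.

Step 5
Reactants: 7 4-geranyl-3,5-bis(methoxymethoxy)phenol
Product: 8 3-geranyl-6-hydroxy-2,4-bis(methoxymethoxy)benzaldehyde
Conditions: MgCl2 (2 equiv), Et3N (4 equiv), (CH2O)n (6 equiv), MeCN, reflux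
Reagents that add atoms: paraformaldehyde (formaldehyde source), C=O
Why: Casnati–Skattebøl ortho-formylation, in which the magnesium phenoxide delivers formaldehyde only ortho to the hydroxyl and a second formaldehyde oxidises the hydroxymethyl group by hydride transfer; the two ortho positions of 7 are equivalent, so a single aldehyde with the carbonyl carbon meta to geranyl should form under basic conditions that spare the MOM ethers.

Step 6
Reactants: 8 3-geranyl-6-hydroxy-2,4-bis(methoxymethoxy)benzaldehyde
Product: 9 4-geranyl-2-(1-hydroxyprop-2-yn-1-yl)-3,5-bis(methoxymethoxy)phenol (racemic carbinol)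
Conditions: HC≡CMgBr (3.5 equiv, 0.5 M in THF), THF, 0 °C to rt; sat. aq. NH4Cl; used crude
Reagents that add atoms: ethynylmagnesium bromide, C#C[Mg]Br
Why: Grignard 1,2-addition to the aldehyde after the first equivalent has deprotonated the phenol; the carbinol centre forms as a racemate, which is of no consequence because the next step oxidises it away.

Step 7
Reactants: 9 4-geranyl-2-(1-hydroxyprop-2-yn-1-yl)-3,5-bis(methoxymethoxy)phenol
Product: 11 6-geranyl-5,7-bis(methoxymethoxy)chromone (4H-chromen-4-one numbering), via aryl ethynyl ketone 10 (not isolated)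
Conditions: activated MnO2 (15 equiv), CH2Cl2, rt; filter through Celite; K2CO3 (0.2 equiv), acetone, rt
Reagents that add atoms: none
Why: Chemoselective MnO2 oxidation of the benzylic–propargylic alcohol to the ynone, whose ortho-hydroxyl then adds to the terminal alkyne carbon (6-endo-dig oxa-Michael addition) to close the pyranone ring C under conditions that leave MOM ethers and geranyl alkenes untouched.

Step 8
Reactants: 11 6-geranyl-5,7-bis(methoxymethoxy)chromone; 12 phenylboronic acid
Product: 13 (2S)-6-geranyl-5,7-bis(methoxymethoxy)flavanone [(2S)-2-phenyl-2,3-dihydro-4H-chromen-4-one numbering]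
Conditions: [RhCl(C2H4)2]2 (2.5 mol %), (1S,4S)-2,5-diphenylbicyclo[2.2.2]octa-2,5-diene (5.5 mol %), KOH (0.3 equiv, aq.), 12 (2.5 equiv), toluene/H2O 10:1, 40 °C
Reagents that add atoms: none
Why: This is a Hayashi–Miyaura-type asymmetric conjugate addition, a known reaction of chromones: the diene-bound hydroxo-rhodium complex (monovalent rhodium) transmetalates with 12 to a phenyl–rhodium species, which binds the C2=C3 bond of 11 and inserts it syn, placing phenyl on C2 and rhodium on C3 as an oxa-π-allyl enolate. Water protonates that enolate at C3, releasing 13 and returning the hydroxo-rhodium catalyst; no ring is closed. The C2 stereocentre is set by catalyst control alone, because the C2-symmetric diene shields one enantioface of the planar pyranone and phenyl is delivered to the face that gives (2S). The step needs 1,4- rather than 1,2-addition and reaction at the enone rather than at the geranyl alkenes, which is secured because C2=C3 is the only electron-poor alkene and carries an unhindered C2–H, while the trisubstituted geranyl alkenes neither displace the diene nor insert. Both phenols are capped as MOM ethers, so no phenoxide can deactivate the enone, and the substoichiometric base in a two-phase medium should keep retro-oxa-Michael opening of ring C, and with it erosion at C2, slow.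

Step 9
Reactants: 13 (2S)-6-geranyl-5,7-bis(methoxymethoxy)flavanone
Product: 14 (2S)-6-geranyl-5,7-dihydroxyflavanone (CNP0201748.1)
Conditions: HCl (1.25 M in MeOH, 5 equiv), MeOH, rt to 40 °C
Reagents that add atoms: none
Why: Acid-catalysed acetal methanolysis of the two aryl MOM ethers, dilute and cool enough that the trisubstituted alkenes should not be protonated at a useful rate; C2 should hold because ring C opens only through phenoxide or enolate formation, which acid does not provide.

Compound list
1 | phloroglucinol (benzene-1,3,5-triol) | Oc1cc(O)cc(O)c1 | starting material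
2 | 5-[(triisopropylsilyl)oxy]benzene-1,3-diol | Oc1cc(O)cc(O[Si](C(C)C)(C(C)C)C(C)C)c1 | intermediate
3 | [3,5-bis(methoxymethoxy)phenoxy]triisopropylsilane | COCOc1cc(OCOC)cc(O[Si](C(C)C)(C(C)C)C(C)C)c1 | intermediate
4 | geranyl bromide, (2E)-1-bromo-3,7-dimethylocta-2,6-diene | CC(C)=CCC/C(C)=C/CBr | starting material
5 | [2,6-bis(methoxymethoxy)-4-(triisopropylsilyloxy)phenyl]lithium (not isolated) | [Li]c1c(OCOC)cc(O[Si](C(C)C)(C(C)C)C(C)C)cc1OCOC | intermediate
6 | [4-geranyl-3,5-bis(methoxymethoxy)phenoxy]triisopropylsilane | COCOc1cc(O[Si](C(C)C)(C(C)C)C(C)C)cc(OCOC)c1C/C=C(\C)CCC=C(C)C | intermediate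
7 | 4-geranyl-3,5-bis(methoxymethoxy)phenol | COCOc1cc(O)cc(OCOC)c1C/C=C(\C)CCC=C(C)C | intermediate
8 | 3-geranyl-6-hydroxy-2,4-bis(methoxymethoxy)benzaldehyde | O=Cc1c(O)cc(OCOC)c(C/C=C(\C)CCC=C(C)C)c1OCOC | intermediate
9 | 4-geranyl-2-(1-hydroxyprop-2-yn-1-yl)-3,5-bis(methoxymethoxy)phenol, racemic at the carbinol carbon | C#CC(O)c1c(O)cc(OCOC)c(C/C=C(\C)CCC=C(C)C)c1OCOC | intermediate
10 | 1-[3-geranyl-6-hydroxy-2,4-bis(methoxymethoxy)phenyl]prop-2-yn-1-one (not isolated) | C#CC(=O)c1c(O)cc(OCOC)c(C/C=C(\C)CCC=C(C)C)c1OCOC | intermediate
11 | 6-geranyl-5,7-bis(methoxymethoxy)chromone | O=c1ccoc2cc(OCOC)c(C/C=C(\C)CCC=C(C)C)c(OCOC)c12 | intermediate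
12 | phenylboronic acid | OB(O)c1ccccc1 | starting material
13 | (2S)-6-geranyl-5,7-bis(methoxymethoxy)flavanone | O=C1C[C@@H](c2ccccc2)Oc2cc(OCOC)c(C/C=C(\C)CCC=C(C)C)c(OCOC)c21 | intermediate
14 | (2S)-6-geranyl-5,7-dihydroxyflavanone (CNP0201748.1) | CC(C)=CCC/C(C)=C/Cc1c(O)cc2c(c1O)C(=O)C[C@@H](c1ccccc1)O2 | target

Total step count: 9. Longest linear sequence: 9 steps (fully linear from phloroglucinol).

Steps most likely to fail

Step 8. The electron-rich enone, with a 5-alkoxy group beside the carbonyl, may insert slowly; facial selectivity may be insufficient; or base may open ring C and erode C2. The fallback separates bond formation from stereocontrol and sets out from 11. Conjugate addition of 12 under Pd(O2CCF3)2 (divalent palladium), 2,2′-bipyridine, NH4PF6 and water in 1,2-dichloroethane at 60 °C, a base-free cationic aryl-palladium pathway, should give racemic 6-geranyl-5,7-bis(methoxymethoxy)flavanone F1. Preparative chromatography on a chiral polysaccharide phase then separates the wanted enantiomer from (2R)-6-geranyl-5,7-bis(methoxymethoxy)flavanone F2. The route is rejoined at 13.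

Step 7. The terminal ynone may oligomerise, be oxidised further at the electron-rich phenol, or close in the 5-exo sense before the wanted 6-endo closure. The fallback avoids the ynone and sets out from 8. Addition of MeMgBr (3 equiv, THF, 0 °C) should give racemic 4-geranyl-2-(1-hydroxyethyl)-3,5-bis(methoxymethoxy)phenol F3. MnO2 in CH2Cl2 oxidises it to 1-[3-geranyl-6-hydroxy-2,4-bis(methoxymethoxy)phenyl]ethan-1-one F4. Condensation with N,N-dimethylformamide dimethyl acetal (toluene, 90 °C) gives (E)-3-(dimethylamino)-1-[3-geranyl-6-hydroxy-2,4-bis(methoxymethoxy)phenyl]prop-2-en-1-one F5. Warming F5 in acetic acid at 60 °C, an acid weak enough for aryl MOM ethers, should close ring C by addition–elimination with loss of dimethylamine. The route is rejoined at 11.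

Step 9. Protonation of the geranyl alkenes may lead to cyclisation onto the flanking phenols or along the chain before both acetals are gone. The fallback replaces protic acid by silyl transfer and sets out from 13. TMSOTf (4 equiv) with 2,2′-bipyridyl (6 equiv) in MeCN at 0 °C to rt should convert both aryl MOM ethers into silyl ethers through N-(methoxymethyl)bipyridinium salts, giving (2S)-6-geranyl-5,7-bis(trimethylsilyloxy)flavanone F6. Addition of water hydrolyses the aryl silyl ethers. The route is rejoined at 14.

Further compounds
F1 | step 8 | racemic 6-geranyl-5,7-bis(methoxymethoxy)flavanone | O=C1CC(c2ccccc2)Oc2cc(OCOC)c(C/C=C(\C)CCC=C(C)C)c(OCOC)c21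
F2 | step 8 | (2R)-6-geranyl-5,7-bis(methoxymethoxy)flavanone | O=C1C[C@H](c2ccccc2)Oc2cc(OCOC)c(C/C=C(\C)CCC=C(C)C)c(OCOC)c21
F3 | step 7 | 4-geranyl-2-(1-hydroxyethyl)-3,5-bis(methoxymethoxy)phenol (racemic) | CC(O)c1c(O)cc(OCOC)c(C/C=C(\C)CCC=C(C)C)c1OCOC
F4 | step 7 | 1-[3-geranyl-6-hydroxy-2,4-bis(methoxymethoxy)phenyl]ethan-1-one | CC(=O)c1c(O)cc(OCOC)c(C/C=C(\C)CCC=C(C)C)c1OCOC
F5 | step 7 | (E)-3-(dimethylamino)-1-[3-geranyl-6-hydroxy-2,4-bis(methoxymethoxy)phenyl]prop-2-en-1-one | CN(C)/C=C/C(=O)c1c(O)cc(OCOC)c(C/C=C(\C)CCC=C(C)C)c1OCOC
F6 | step 9 | (2S)-6-geranyl-5,7-bis(trimethylsilyloxy)flavanone | CC(C)=CCC/C(C)=C/Cc1c(O[Si](C)(C)C)cc2c(c1O[Si](C)(C)C)C(=O)C[C@@H](c1ccccc1)O2
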